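Quenching takes the electrophile faster than the main step does at the start, with half-lives of 7.9 s against 60 s, each for its step alone at charged concentrations.

    electrophile + nucleophile → acid + product + leaving group (k1 = 0.23 M⁻¹ s⁻¹)
    protonated nucleophile ⇌ nucleophile + acid, settled at all times (K2 = 2.0 × 10⁻⁹ M)
    buffer acid ⇌ buffer base + acid, settled at all times (K3 = 6.3 × 10⁻⁷ M)
    nucleophile + product ⇌ idle adduct, settled at all times (K4 = 40 M⁻¹)
    electrophile + protic impurity → quenched substrate (k5 = 22 M⁻¹ s⁻¹)

electrophile 20 mM; nucleophile 50.0 mM; buffer base 60.0 mM; buffer acid 2.00 mM; protic impurity 4.00 mM; time 30 s

- acid is the free proton; pH is minus the decimal logarithm of its molar concentration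
- for product the idle adduct is counted in
- run time (flask): 30 s

* part of the electrophile that has reacted at 30 s
* pH of the solution at 30 s

**Which steps compete for the electrophile?** The main step, with the nucleophile, and quenching, with the protic impurity. At the start their rate ratio is 0.13, so quenching leads.

**Can you compare them without following time?** Yes, by dividing one rate by the other. c(electrophile) and time both drop out. What remains is the product per e-fold: the product made each time c(protic impurity) falls by a factor e, equal to the main rate constant times c(nucleophile) over the quenching rate constant. At the charge that is 0.523 mM.

**Does the impurity last?** I expect not, because its own half-life, ln(2) over the quenching rate constant times c(electrophile), is 1.58 s at the charge, short against 30 s, and the electrophile is charged in excess of it. Its 4.00 mM should therefore take 20.0% of the electrophile.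

**And the rest?** The remaining 16.0 mM reacts in a pseudo-first-order way at 0.0115 s⁻¹. Over 30 s that gives 4.67 mM, hence 43.3% reacted.

**But you held the nucleophile at its charge.** I did, and it falls, so I expect to land somewhat lower.

**Where do the protons go?** To the nucleophile, because the buffer acid's constant is larger than that of the protonated nucleophile. With the adduct ignored, the pH stands 0.813 above the pK of the protonated nucleophile, whose constant is 2.0 × 10⁻⁹ M.

The forecast gave 41% and pH 9.48, holding that “the pH is set by the nucleophile pair”. The flask gives 40.6% and pH 9.49, 2.7 percentage points below my reckoning for the electrophile.

In the flask, quenching and the main step ran together at first: after 3.00 s the impurity stood at 30.5% of its charge and c(leaving group) at 0.586 mM, while the product per e-fold, with c(nucleophile) at its reading of 92.9%, gives 0.577 mM. The main step then ran on, reaching 4.12 mM of leaving group at 30.0 s. In the neighbour with 120 mM of nucleophile, the product per e-fold is 1.25 mM, and its impurity fell to 0.0525%. Free nucleophile at its end reading of 78.9% and at its charge gives 7.45 mM and 9.44 mM, and its leaving group reads 8.36 mM.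

The rate constants are invented; what happens was integrated by code.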